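**Strategy.** The oxolane is cut at O1–C2 and C4–C5: O1/C5 are one formaldehyde unit, and C2–C3–C4 is a trans donor–acceptor cyclopropane with aryl-bearing C2 as donor and malonate carbon C4 as acceptor. A Lewis-acid (3+2) annulation closes the five-membered ring in one operation and forms both ring bonds. Backside attack at benzylic C2 inverts that centre, so the trans cyclopropane from the cyclopropanation becomes the 2,3-cis oxolane while C3 stays as it is. The precursor is an enantiopure trans 2-(silyloxymethyl)-3-(3,4,5-trimethoxyphenyl)cyclopropane-1,1-diester from an aminocatalytic cyclopropanation, carried as the acid-robust TBDPS ether. Dealkoxycarbonylation, Weinreb acylation of an aryllithium with thermodynamic setting of C4, and desilylation complete the target.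

Key step: step 4

Remark: oxolane atoms carry the numbering of the target throughout (O1, C2 aryl, C3 CH2O, C4 acyl, C5 CH2), and paraformaldehyde is written as its monomer.

**Route**

Step 1
Reactants: 1 (E)-3,4,5-trimethoxycinnamaldehyde; 2 dimethyl bromomalonate
Product: 3 dimethyl (2S,3R)-2-formyl-3-(3,4,5-trimethoxyphenyl)cyclopropane-1,1-dicarboxylate (trans)
Conditions: (R)-2-[diphenyl(trimethylsilyloxy)methyl]pyrrolidine (10 mol%), 2,6-lutidine (1.1 equiv), CH2Cl2, 0 °C to rt
Reagents that add atoms: none
Why: Aminocatalytic Michael-initiated ring-closure cyclopropanation: the E-iminium ion of 1 should take up the bromomalonate anion at the β-carbon on the face left open by the catalyst's diphenyl(silyloxy)methyl group, and the resulting enamine closes the ring by 3-exo-tet displacement of bromide, so the (R)-catalyst should set the aryl carbon as R and the ring closure the trans (2S) formyl carbon.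

Step 2
Reactants: 3 dimethyl (2S,3R)-2-formyl-3-(3,4,5-trimethoxyphenyl)cyclopropane-1,1-dicarboxylate
Product: 4 dimethyl (2S,3R)-2-(hydroxymethyl)-3-(3,4,5-trimethoxyphenyl)cyclopropane-1,1-dicarboxylate
Conditions: NaBH4, MeOH, −10 °C, short contact; pH 7 buffer
Reagents that add atoms: none
Why: Chemoselective borohydride reduction of the aldehyde beside the malonate esters; low temperature, short contact and a neutral quench should keep the new alkoxide from lactonising onto the cis ester, and no stereocentre is touched.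

Step 3
Reactants: 4 dimethyl (2S,3R)-2-(hydroxymethyl)-3-(3,4,5-trimethoxyphenyl)cyclopropane-1,1-dicarboxylate
Product: 5 dimethyl (2S,3R)-2-[(tert-butyldiphenylsilyloxy)methyl]-3-(3,4,5-trimethoxyphenyl)cyclopropane-1,1-dicarboxylate (trans)
Conditions: TBDPSCl, imidazole, CH2Cl2, 0 °C to rt (crude 4 used at once)
Reagents that add atoms: tert-butyl(chloro)diphenylsilane, CC(C)(C)[Si](Cl)(c1ccccc1)c1ccccc1
Why: Imidazole-promoted silylation of a primary alcohol; the TBDPS ether is chosen because it should withstand the triflate Lewis acid of step 4 and the hot chloride of step 5 better than a smaller trialkylsilyl ether, and immediate silylation forestalls lactonisation.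

Step 4
Reactants: 5 dimethyl (2S,3R)-2-[(tert-butyldiphenylsilyloxy)methyl]-3-(3,4,5-trimethoxyphenyl)cyclopropane-1,1-dicarboxylate; 6 paraformaldehyde
Product: 7 dimethyl (2S,3S)-3-[(tert-butyldiphenylsilyloxy)methyl]-2-(3,4,5-trimethoxyphenyl)oxolane-4,4-dicarboxylate (2,3-cis)
Conditions: Sn(OTf)2 (10 mol%), (CH2O)n (5 equiv), ClCH2CH2Cl, rt (to 45 °C if slow)
Reagents that add atoms: none
Why: Sn(II) chelates the geminal diester and polarises the bond between the aryl-bearing and the malonate carbon; the formaldehyde oxygen then opens the ring at the benzylic carbon from the side opposite the departing malonate (SN2-like, within an intimate ion pair) to form O1–C2, and the tin malonate enolate adds to the resulting oxocarbenium carbon to form C4–C5. The closest known reaction type is the Lewis-acid-catalysed (3+2) annulation of 2-arylcyclopropane-1,1-diesters with aldehydes, which is stereospecific with inversion at the donor carbon. The oxolane closes by an aldol-type attack that is formally 5-endo-trig at the oxocarbenium ion and enolexo at the malonate, a closure that is routine for such cation–enolate pairs. The only centre that changes is C2, and it is substrate-controlled: backside attack turns the (3R) cyclopropane carbon into (2S) while C3 is untouched, so the trans cyclopropane should give the 2,3-cis oxolane. The step needs attack at the aryl-bearing carbon and not at the silyloxymethyl-bearing one, which benzylic stabilisation secures, and it needs inversion to outrun ionisation, which the only moderately donating 3,4,5-trimethoxyphenyl group, the mild catalytic Lewis acid and ambient temperature favour; formaldehyde creates no stereocentre at C5.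

Step 5
Reactants: 7 dimethyl (2S,3S)-3-[(tert-butyldiphenylsilyloxy)methyl]-2-(3,4,5-trimethoxyphenyl)oxolane-4,4-dicarboxylate
Product: 8 methyl (2S,3S)-3-[(tert-butyldiphenylsilyloxy)methyl]-2-(3,4,5-trimethoxyphenyl)oxolane-4-carboxylate (mixture of C4 epimers)
Conditions: LiCl (3 equiv), H2O (2 equiv), DMSO, 150 °C
Reagents that add atoms: none
Why: Krapcho dealkoxycarbonylation: chloride demethylates one ester by SN2, the carboxylate loses CO2 and water protonates the ester enolate; either C4 epimer is acceptable because C4 is set under equilibrating conditions in step 7.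

Step 6
Reactants: 8 methyl (2S,3S)-3-[(tert-butyldiphenylsilyloxy)methyl]-2-(3,4,5-trimethoxyphenyl)oxolane-4-carboxylate
Product: 9 (2S,3S)-3-[(tert-butyldiphenylsilyloxy)methyl]-N-methoxy-N-methyl-2-(3,4,5-trimethoxyphenyl)oxolane-4-carboxamide (mixture of C4 epimers)
Conditions: MeNHOMe·HCl (2 equiv), i-PrMgCl (4 equiv), THF, −20 to 0 °C
Reagents that add atoms: N,O-dimethylhydroxylamine hydrochloride, CNOC.Cl
Why: Weinreb amide formation by direct aminolysis of the methyl ester with the chloromagnesium amide of N,O-dimethylhydroxylamine, which tolerates the silyl ether and needs no free acid.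

Step 7
Reactants: 9 (2S,3S)-3-[(tert-butyldiphenylsilyloxy)methyl]-N-methoxy-N-methyl-2-(3,4,5-trimethoxyphenyl)oxolane-4-carboxamide; 10 5-bromo-1,2,3-trimethoxybenzene
Product: 13 [(2S,3S,4R)-3-[(tert-butyldiphenylsilyloxy)methyl]-2-(3,4,5-trimethoxyphenyl)oxolan-4-yl](3,4,5-trimethoxyphenyl)methanone, via 3,4,5-trimethoxyphenyllithium 11 (not isolated), via C4-epimeric ketone 12 (not isolated)
Conditions: 10 (1.6 equiv), n-BuLi (1.5 equiv), THF, −78 °C; then 9, −78 °C; aq. NH4Cl; then DBU (0.3 equiv), CH2Cl2, rt
Reagents that add atoms: none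
Why: Weinreb ketone synthesis: bromine–lithium exchange gives the aryllithium, whose adduct with the amide stays a chelated tetrahedral intermediate until the quench so that over-addition should not occur, and DBU-mediated enolisation then equilibrates C4 to the (4R) isomer, in which the aroyl group is trans to the C3 silyloxymethyl group and to the C2 aryl group (thermodynamic control).

Step 8
Reactants: 13 [(2S,3S,4R)-3-[(tert-butyldiphenylsilyloxy)methyl]-2-(3,4,5-trimethoxyphenyl)oxolan-4-yl](3,4,5-trimethoxyphenyl)methanone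
Product: 14 [(2S,3S,4R)-3-(hydroxymethyl)-2-(3,4,5-trimethoxyphenyl)oxolan-4-yl](3,4,5-trimethoxyphenyl)methanone
Conditions: TBAF (2 equiv), AcOH (2 equiv), THF, 0 °C to rt
Reagents that add atoms: none
Why: Fluoride cleavage of the silyl ether, buffered with acetic acid so that the ketone α-centre C4 is not re-enolised; the 3,4-trans product cannot close to a cyclic hemiketal and should be obtained as the open hydroxy ketone.

**Compound list**

1 | (E)-3,4,5-trimethoxycinnamaldehyde | COc1cc(/C=C/C=O)cc(OC)c1OC | starting material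
2 | dimethyl bromomalonate | COC(=O)C(Br)C(=O)OC | starting material
3 | dimethyl (2S,3R)-2-formyl-3-(3,4,5-trimethoxyphenyl)cyclopropane-1,1-dicarboxylate | COC(=O)C1(C(=O)OC)[C@@H](c2cc(OC)c(OC)c(OC)c2)[C@@H]1C=O | intermediate
4 | dimethyl (2S,3R)-2-(hydroxymethyl)-3-(3,4,5-trimethoxyphenyl)cyclopropane-1,1-dicarboxylate | COC(=O)C1(C(=O)OC)[C@@H](c2cc(OC)c(OC)c(OC)c2)[C@@H]1CO | intermediate
5 | dimethyl (2S,3R)-2-[(tert-butyldiphenylsilyloxy)methyl]-3-(3,4,5-trimethoxyphenyl)cyclopropane-1,1-dicarboxylate | COC(=O)C1(C(=O)OC)[C@@H](c2cc(OC)c(OC)c(OC)c2)[C@@H]1CO[Si](c1ccccc1)(c1ccccc1)C(C)(C)C | intermediate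
6 | paraformaldehyde (monomer shown) | C=O | starting material
7 | dimethyl (2S,3S)-3-[(tert-butyldiphenylsilyloxy)methyl]-2-(3,4,5-trimethoxyphenyl)oxolane-4,4-dicarboxylate | COC(=O)C1(C(=O)OC)CO[C@H](c2cc(OC)c(OC)c(OC)c2)[C@@H]1CO[Si](c1ccccc1)(c1ccccc1)C(C)(C)C | intermediate
8 | methyl (2S,3S)-3-[(tert-butyldiphenylsilyloxy)methyl]-2-(3,4,5-trimethoxyphenyl)oxolane-4-carboxylate, C4 epimers | COC(=O)C1CO[C@H](c2cc(OC)c(OC)c(OC)c2)[C@@H]1CO[Si](c1ccccc1)(c1ccccc1)C(C)(C)C | intermediate
9 | (2S,3S)-3-[(tert-butyldiphenylsilyloxy)methyl]-N-methoxy-N-methyl-2-(3,4,5-trimethoxyphenyl)oxolane-4-carboxamide, C4 epimers | CON(C)C(=O)C1CO[C@H](c2cc(OC)c(OC)c(OC)c2)[C@@H]1CO[Si](c1ccccc1)(c1ccccc1)C(C)(C)C | intermediate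
10 | 5-bromo-1,2,3-trimethoxybenzene | COc1cc(Br)cc(OC)c1OC | starting material
11 | 3,4,5-trimethoxyphenyllithium | [Li]c1cc(OC)c(OC)c(OC)c1 | intermediate
12 | [(2S,3S)-3-[(tert-butyldiphenylsilyloxy)methyl]-2-(3,4,5-trimethoxyphenyl)oxolan-4-yl](3,4,5-trimethoxyphenyl)methanone, C4 epimers | COc1cc(C(=O)C2CO[C@H](c3cc(OC)c(OC)c(OC)c3)[C@@H]2CO[Si](c2ccccc2)(c2ccccc2)C(C)(C)C)cc(OC)c1OC | intermediate
13 | [(2S,3S,4R)-3-[(tert-butyldiphenylsilyloxy)methyl]-2-(3,4,5-trimethoxyphenyl)oxolan-4-yl](3,4,5-trimethoxyphenyl)methanone | COc1cc(C(=O)[C@H]2CO[C@H](c3cc(OC)c(OC)c(OC)c3)[C@@H]2CO[Si](c2ccccc2)(c2ccccc2)C(C)(C)C)cc(OC)c1OC | intermediate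
14 | [(2S,3S,4R)-3-(hydroxymethyl)-2-(3,4,5-trimethoxyphenyl)oxolan-4-yl](3,4,5-trimethoxyphenyl)methanone | COc1cc(C(=O)[C@H]2CO[C@H](c3cc(OC)c(OC)c(OC)c3)[C@@H]2CO)cc(OC)c1OC | target

**Count**

Total steps: 8. Longest linear sequence: 8 steps (from 1); 6 and 10 enter as commercial materials.

**Steps most likely to fail**

Step 4. The activated cyclopropane may ionise to an open benzylic zwitterion before formaldehyde arrives, which would erode the configuration at C2 or lead to hydride shift to an alkene. Formaldehyde may also be taken up more than once, or may hydroxymethylate the electron-rich ring. Fallback, from 5 back to 7: the same cyclopropane is annulated with (E)-cinnamaldehyde, a fast and well-behaved partner for this reaction class (Sn(OTf)2, CH2Cl2, rt), to give dimethyl (2S,3S)-5-[(E)-2-phenylethenyl]-3-[(tert-butyldiphenylsilyloxy)methyl]-2-(3,4,5-trimethoxyphenyl)oxolane-4,4-dicarboxylate F1 (2,5-cis expected). Lemieux–Johnson cleavage of the styryl group (OsO4 cat., NaIO4, 2,6-lutidine, dioxane–water) should give the 5-formyl oxolane diester F2. Tsuji–Wilkinson decarbonylation (RhCl(PPh3)3, toluene or benzonitrile, reflux) would then replace the formyl group by hydrogen and return 7. The extra carbon is excised instead of formaldehyde being used, and the C5 centre created on the way disappears.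

Step 5. At 150 °C the silyl ether may be lost to chloride and water, or the ester enolate may expel the ring oxygen (β-alkoxide elimination) and open the oxolane. Fallback, from 7 back to 8: monosaponification with LiOH (1.05 equiv, THF–water, 0 °C), expected at the ester anti to the C3 substituent, gives the malonic half-acid 4-(methoxycarbonyl)-3-[(tert-butyldiphenylsilyloxy)methyl]-2-(3,4,5-trimethoxyphenyl)oxolane-4-carboxylic acid F3. Thermal decarboxylation (toluene, Et3N cat., 100–110 °C) should then deliver 8 without chloride and at a much lower temperature.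

Step 7. The aryllithium may deprotonate the amide α-C–H instead of adding, returning amide after the quench, or the base equilibration may trigger ring opening by β-elimination from the ketone enolate. Fallback, from 9 back to 12: reduction of the Weinreb amide with DIBAL-H (THF, −78 °C) gives the oxolane-4-carbaldehyde F4. Addition of the less basic 3,4,5-trimethoxyphenylmagnesium bromide (from 10 and Mg, THF, −40 °C) gives the secondary carbinol F5. Dess–Martin oxidation then furnishes ketone 12, which is equilibrated to 13 as in step 7.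

**Further compounds**

F1 | step 4 | dimethyl (2S,3S)-5-[(E)-2-phenylethenyl]-3-[(tert-butyldiphenylsilyloxy)methyl]-2-(3,4,5-trimethoxyphenyl)oxolane-4,4-dicarboxylate (2,5-cis) | COC(=O)C1(C(=O)OC)[C@H](/C=C/c2ccccc2)O[C@H](c2cc(OC)c(OC)c(OC)c2)[C@@H]1CO[Si](c1ccccc1)(c1ccccc1)C(C)(C)C
F2 | step 4 | dimethyl (2S,3S)-5-formyl-3-[(tert-butyldiphenylsilyloxy)methyl]-2-(3,4,5-trimethoxyphenyl)oxolane-4,4-dicarboxylate (2,5-cis) | COC(=O)C1(C(=O)OC)[C@H](C=O)O[C@H](c2cc(OC)c(OC)c(OC)c2)[C@@H]1CO[Si](c1ccccc1)(c1ccccc1)C(C)(C)C
F3 | step 5 | (2S,3S)-4-(methoxycarbonyl)-3-[(tert-butyldiphenylsilyloxy)methyl]-2-(3,4,5-trimethoxyphenyl)oxolane-4-carboxylic acid (C4 not defined) | COC(=O)C1(C(=O)O)CO[C@H](c2cc(OC)c(OC)c(OC)c2)[C@@H]1CO[Si](c1ccccc1)(c1ccccc1)C(C)(C)C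
F4 | step 7 | (2S,3S)-3-[(tert-butyldiphenylsilyloxy)methyl]-2-(3,4,5-trimethoxyphenyl)oxolane-4-carbaldehyde (C4 epimers) | O=CC1CO[C@H](c2cc(OC)c(OC)c(OC)c2)[C@@H]1CO[Si](c1ccccc1)(c1ccccc1)C(C)(C)C
F5 | step 7 | [(2S,3S)-3-[(tert-butyldiphenylsilyloxy)methyl]-2-(3,4,5-trimethoxyphenyl)oxolan-4-yl](3,4,5-trimethoxyphenyl)methanol (C4 and carbinol epimers) | COc1cc(C(O)C2CO[C@H](c3cc(OC)c(OC)c(OC)c3)[C@@H]2CO[Si](c2ccccc2)(c2ccccc2)C(C)(C)C)cc(OC)c1OC
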